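**Retrosynthetic overview**
- The target is traced back to its 2,13-diol (selective acylation of the secondary C2 hydroxyl); the C12–C13 bond and C13 come from lithiation–borylation of a C12 boronic ester with an (R)-butenyl carbamate; C7=C8 comes from a C7 ketone by reduction and anti-elimination.
- The decalin is traced back to an acyclic trienal by an intramolecular Diels–Alder reaction that makes C5–C10 and C8–C9, closes rings A and B together and sets C5, C9 and C10 from the single stereocentre C2.
- Enabling feature: ring B (C5–C6–C7–C8–C9–C10) is a cyclohexene retron once C7=C8 is read as a C7 ketone (silyl enol ether C6=C7 in the adduct) and C11 as a formyl group. C1–C4 of ring A are the four-carbon tether, and the equatorial C2 oxygen, flanked by quaternary C4 and C10, fixes the face.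
- The trienal comes from (R)-epichlorohydrin (C1–C3), prenyl Grignard (C4, C5, C18, C19), acetylide/AlMe3/ClCO2Me (C9, C10, C20, C11) and ethyl vinyl ketone (C6–C8, C17).
- Ring order: no ring before step 9; rings A and B form together in step 9; no ring afterwards.

Key step: step 9

Remark (convention): positions carry labdane numbers (C1–C20, ester oxygen on C2); α means the face of the C10 methyl group, β the opposite face; TBS = tert-butyldimethylsilyl.
Remark (assumption): without copper, prenylmagnesium chloride is taken to open the terminal epoxide through its γ-carbon, as allylic Grignard reagents normally do.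

Step 1
Reactants: 1 (R)-epichlorohydrin; 2 prenylmagnesium chloride
Product: 3 (R)-1-chloro-4,4-dimethylhex-5-en-2-ol
Conditions: THF, −78 → −20 °C; aq. NH4Cl
Reagents that add atoms: none
Why: Uncatalysed allylic Grignard reagents open terminal epoxides at the CH2 carbon through their γ-terminus (SE2′ epoxide allylation), which should deliver the C4 gem-dimethyl/vinyl unit while the stereocentre of 1 (future C2) is not touched and no new stereocentre forms.

Step 2
Reactants: 3 (R)-1-chloro-4,4-dimethylhex-5-en-2-ol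
Product: 5 (S)-6,6-dimethyloct-7-en-1-yn-4-ol, via epoxide 4 (not isolated)
Conditions: LiC≡CH·H2NCH2CH2NH2 (3 equiv), DMSO, 0 °C → rt; H2O
Reagents that add atoms: lithium acetylide–ethylenediamine complex, [Li]C#C.NCCN
Why: The chlorohydrin alkoxide should close to the terminal epoxide, which the acetylide opens at its unsubstituted carbon (epoxide alkynylation), so C2 keeps its configuration and C9/C10 arrive as a terminal alkyne.

Step 3
Reactants: 5 (S)-6,6-dimethyloct-7-en-1-yn-4-ol
Product: 6 (S)-tert-butyl[(6,6-dimethyloct-7-en-1-yn-4-yl)oxy]dimethylsilane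
Conditions: TBSCl, imidazole, DMF, rt
Reagents that add atoms: tert-butyldimethylsilyl chloride, CC(C)(C)[Si](C)(C)Cl
Why: Standard silylation protects the C2 hydroxyl as the bulky ether that later steers the cycloaddition; no stereocentre is affected.

Step 4
Reactants: 6 (S)-tert-butyl[(6,6-dimethyloct-7-en-1-yn-4-yl)oxy]dimethylsilane
Product: 8 methyl (2E,5S)-5-(TBS-oxy)-3,7,7-trimethylnona-2,8-dienoate, via alkenylalane 7 (not isolated)
Conditions: AlMe3 (2.5 equiv), Cp2ZrCl2 (25 mol %), CH2Cl2, 0 °C → rt; then n-BuLi, THF, −78 °C; ClCO2Me, −78 → 0 °C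
Reagents that add atoms: trimethylaluminium, C[Al](C)C; methyl chloroformate, COC(Cl)=O
Why: Zirconium-catalysed syn-methylalumination of the terminal alkyne (Negishi carboalumination) puts CH3 on C10 and aluminium on C9, and acylation of the derived alanate with retention should give the (E)-enoate, the dienophile geometry that later places C20 and C11 cis.

Step 5
Reactants: 8 methyl (2E,5S)-5-(TBS-oxy)-3,7,7-trimethylnona-2,8-dienoate; 9 ethyl vinyl ketone (pent-1-en-3-one)
Product: 10 methyl (2E,5S,8E)-5-(TBS-oxy)-3,7,7-trimethyl-10-oxododeca-2,8-dienoate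
Conditions: 9 (4 equiv), second-generation Hoveyda–Grubbs catalyst RuCl2(H2IMes)(=CH-C6H4-2-Oi-Pr) (5 mol %), CH2Cl2, 40 °C
Reagents that add atoms: none
Why: Olefin cross-metathesis between the hindered monosubstituted alkene and an excess of the electron-poor vinyl ketone should be (E)-selective and leave the trisubstituted enoate untouched.

Step 6
Reactants: 10 methyl (2E,5S,8E)-5-(TBS-oxy)-3,7,7-trimethyl-10-oxododeca-2,8-dienoate
Product: 11 methyl (2E,5S,8E,10Z)-5,10-bis(TBS-oxy)-3,7,7-trimethyldodeca-2,8,10-trienoate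
Conditions: TBSOTf, Et3N, CH2Cl2, −78 → 0 °C
Reagents that add atoms: tert-butyldimethylsilyl trifluoromethanesulfonate, CC(C)(C)[Si](C)(C)OS(=O)(=O)C(F)(F)F
Why: Soft enolisation of the ethyl ketone (silyl triflate/amine) should give the (Z)-2-silyloxy-1,3-diene with the C8 methyl in the outside position, while the ester and the silyl ether are inert.

Step 7
Reactants: 11 methyl (2E,5S,8E,10Z)-5,10-bis(TBS-oxy)-3,7,7-trimethyldodeca-2,8,10-trienoate
Product: 12 (2E,5S,8E,10Z)-5,10-bis(TBS-oxy)-3,7,7-trimethyldodeca-2,8,10-trien-1-ol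
Conditions: (i-Bu)2AlH (2.2 equiv), CH2Cl2, −78 °C; aq. KNaC4H4O6 (Rochelle salt)
Reagents that add atoms: none
Why: Diisobutylaluminium hydride reduces the conjugated ester 1,2 to the allylic alcohol at low temperature without touching the silyl dienol ether.

Step 8
Reactants: 12 (2E,5S,8E,10Z)-5,10-bis(TBS-oxy)-3,7,7-trimethyldodeca-2,8,10-trien-1-ol
Product: 13 (2E,5S,8E,10Z)-5,10-bis(TBS-oxy)-3,7,7-trimethyldodeca-2,8,10-trienal
Conditions: MnO2 (activated, excess), CH2Cl2, rt
Reagents that add atoms: none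
Why: MnO2 oxidises only the allylic alcohol under neutral conditions, which should give the (E)-enal without isomerisation or loss of the acid-labile dienol ether.

Step 9
Reactants: 13 (2E,5S,8E,10Z)-5,10-bis(TBS-oxy)-3,7,7-trimethyldodeca-2,8,10-trienal
Product: 15 2β-(TBS-oxy)-7-oxo-12,13,14,15,16-pentanorlabdan-11-al (5β-H, 8α-CH3, 9α-CHO, 10α-CH3), via silyl enol ether cycloadduct 14 (not isolated)
Conditions: Me2AlCl (1.2 equiv), CH2Cl2, −78 → −30 °C; then 1 M HCl, THF, 0 °C
Reagents that add atoms: none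
Why: Me2AlCl binds the formyl group and triggers a concerted, asynchronous [4+2] cycloaddition of the C5=C6–C7(OSi)=C8 diene to the C9=C10 enal double bond, the closest known reaction type being the Lewis-acid-promoted type 1 intramolecular Diels–Alder reaction of 1,3,9-decatrienes with a terminal activating carbonyl group, and the acidic work-up then hydrolyses the silyl enol ether to the C7 ketone. Ring B is closed as the six-membered cycloadduct by both new bonds (C5–C10 leading, C8–C9 following), and ring A is closed by the C5–C10 bond across the four-carbon tether C1–C4 in a chair-like fused six-membered array. C9 and C10 are set relative to each other by the (E)-geometry of the dienophile (suprafacial addition puts C11 and C20 cis), and C5 relative to C10 by the endo orientation of the aluminium-bound formyl group, which forces the tether anti and hence the trans ring fusion. The absolute sense comes from C2, because in the chair-like tether the OTBS group stays equatorial (an axial position would be 1,3-diaxial to the C10 methyl and one C4 methyl), so the diene adds to the face that puts C20 trans to the C2 oxygen. The transient C8 centre follows from the (Z)-enol ether (methyl outside) and is corrected in step 10. The step needs endo/anti and π-facial selectivity, which the Lewis-acid-bound formyl group and the C2 stereocentre between the two quaternary carbons should secure, while the tether fixes the regiochemistry.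

Step 10
Reactants: 15 2β-(TBS-oxy)-7-oxo-12,13,14,15,16-pentanorlabdan-11-al
Product: 16 2β-(TBS-oxy)-13,14,15,16-tetranorlabd-11-en-7-one (5β-H, 8β-CH3, 9β-H, 10α-CH3)
Conditions: Ph3PCH3Br, KN(SiMe3)2, THF, −78 → 0 °C; then K2CO3, MeOH, rt
Reagents that add atoms: methyltriphenylphosphonium bromide, C[P+](c1ccccc1)(c1ccccc1)c1ccccc1.[Br-]
Why: Wittig methylenation should be selective for the aldehyde over the hindered ketone at low temperature, and the base then equilibrates C8 to the equatorial (β) methyl epimer, which relieves the 1,3-diaxial clash with the C10 methyl, while C9 already carries its substituent equatorially.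

Step 11
Reactants: 16 2β-(TBS-oxy)-13,14,15,16-tetranorlabd-11-en-7-one
Product: 17 2β-(TBS-oxy)-13,14,15,16-tetranorlabd-11-en-7β-ol (axial OH, 8β-CH3)
Conditions: Li[HB(s-Bu)3] (L-Selectride), THF, −78 °C; then H2O
Reagents that add atoms: none
Why: The bulky trialkylborohydride attacks the C7 ketone from the equatorial direction, which should give the axial (7β) alcohol cis to the C8 methyl (L-Selectride reduction of a 2-alkylcyclohexanone).

Step 12
Reactants: 17 2β-(TBS-oxy)-13,14,15,16-tetranorlabd-11-en-7β-ol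
Product: 18 2β-(TBS-oxy)-13,14,15,16-tetranorlabda-7,11-diene
Conditions: POCl3, pyridine, 0 → 60 °C
Reagents that add atoms: none
Why: The axial dichlorophosphate should undergo anti-periplanar E2 elimination with the axial tertiary hydrogen at C8 (Zaitsev orientation, as in the dehydration of axial 2-methylcyclohexanol-type alcohols), giving the trisubstituted C7=C8 alkene.

Step 13
Reactants: 18 2β-(TBS-oxy)-13,14,15,16-tetranorlabda-7,11-diene
Product: 19 2β-(TBS-oxy)-12-(4,4,5,5-tetramethyl-1,3,2-dioxaborolan-2-yl)-13,14,15,16-tetranorlabd-7-ene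
Conditions: pinacolborane, [Ir(cod)Cl]2 (1.5 mol %), dppm (3 mol %), CH2Cl2, rt
Reagents that add atoms: pinacolborane, CC1(C)OBOC1(C)C
Why: Iridium-catalysed hydroboration with pinacolborane is anti-Markovnikov and selective for the monosubstituted alkene over the trisubstituted ring alkene, which should give the primary C12 boronic ester.

Step 14
Reactants: 20 (R)-but-3-en-2-ol
Product: 21 (R)-but-3-en-2-yl N,N-diisopropylcarbamate
Conditions: i-Pr2NC(O)Cl, Et3N, CH2Cl2, reflux
Reagents that add atoms: N,N-diisopropylcarbamoyl chloride, CC(C)N(C(C)C)C(Cl)=O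
Why: Carbamoylation of the enantiopure secondary allylic alcohol gives the carbamate needed for directed α-lithiation, without touching the stereocentre.

Step 15
Reactants: 21 (R)-but-3-en-2-yl N,N-diisopropylcarbamate; 19 2β-(TBS-oxy)-12-(pinacolboryl)-13,14,15,16-tetranorlabd-7-ene
Product: 25 (13S)-2β-(TBS-oxy)labda-7,14-dien-13-ol, via lithiated carbamate 22 (not isolated), via boronate complex 23 (not isolated), via tertiary boronic ester 24 (not isolated)
Conditions: 21, s-BuLi, TMEDA, Et2O, −78 °C; then 19; MgBr2·OEt2, MeOH, −78 °C → rt; then NaOH, H2O2, THF, 0 °C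
Reagents that add atoms: hydrogen peroxide, OO
Why: In this lithiation–borylation the configurationally stable α-lithiated allylic carbamate adds to the boronic ester with retention, the 1,2-metallate rearrangement expels the carbamate with inversion and oxidation of the C–B bond goes with retention, so the (R)-carbamate should be transferred stereospecifically into the (13S) tertiary vinyl carbinol.

Step 16
Reactants: 25 (13S)-2β-(TBS-oxy)labda-7,14-dien-13-ol
Product: 26 (13S)-labda-7,14-diene-2β,13-diol
Conditions: Bu4NF, THF, rt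
Reagents that add atoms: none
Why: Fluoride cleaves the secondary silyl ether, and the tertiary allylic alcohol and both alkenes are stable to these conditions.

Step 17
Reactants: 26 (13S)-labda-7,14-diene-2β,13-diol; 27 3-methylbut-2-enoic acid
Product: 28 (13S)-2β-(3-methylbut-2-enoyloxy)labda-7,14-dien-13-ol (target)
Conditions: DCC, DMAP (cat.), CH2Cl2, 0 °C → rt
Reagents that add atoms: none
Why: Steglich esterification should acylate the unhindered equatorial secondary C2 hydroxyl and leave the tertiary allylic C13 hydroxyl untouched, giving the target.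

**Compound list**
1 | (R)-epichlorohydrin, (R)-2-(chloromethyl)oxirane | ClC[C@H]1CO1 | starting material
2 | prenylmagnesium chloride, (3-methylbut-2-en-1-yl)magnesium chloride | CC(C)=CC[Mg]Cl | starting material
3 | (R)-1-chloro-4,4-dimethylhex-5-en-2-ol | C=CC(C)(C)C[C@@H](O)CCl | intermediate
4 | (R)-2-(2,2-dimethylbut-3-en-1-yl)oxirane (not isolated) | C=CC(C)(C)C[C@@H]1CO1 | intermediate
5 | (S)-6,6-dimethyloct-7-en-1-yn-4-ol | C=CC(C)(C)C[C@@H](O)CC#C | intermediate
6 | (S)-tert-butyl[(6,6-dimethyloct-7-en-1-yn-4-yl)oxy]dimethylsilane | C=CC(C)(C)C[C@@H](O[Si](C)(C)C(C)(C)C)CC#C | intermediate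
7 | (E)-alkenyldimethylalane from syn-methylalumination of 6: CH3 on C10, AlMe2 on C9 (not isolated) | C=CC(C)(C)C[C@@H](O[Si](C)(C)C(C)(C)C)C/C(C)=C/[Al](C)C | intermediate
8 | methyl (2E,5S)-5-(TBS-oxy)-3,7,7-trimethylnona-2,8-dienoate | C=CC(C)(C)C[C@@H](O[Si](C)(C)C(C)(C)C)C/C(C)=C/C(=O)OC | intermediate
9 | ethyl vinyl ketone (pent-1-en-3-one) | C=CC(=O)CC | starting material
10 | methyl (2E,5S,8E)-5-(TBS-oxy)-3,7,7-trimethyl-10-oxododeca-2,8-dienoate | CCC(=O)/C=C/C(C)(C)C[C@@H](O[Si](C)(C)C(C)(C)C)C/C(C)=C/C(=O)OC | intermediate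
11 | methyl (2E,5S,8E,10Z)-5,10-bis(TBS-oxy)-3,7,7-trimethyldodeca-2,8,10-trienoate | C/C=C(O[Si](C)(C)C(C)(C)C)/C=C/C(C)(C)C[C@@H](O[Si](C)(C)C(C)(C)C)C/C(C)=C/C(=O)OC | intermediate
12 | (2E,5S,8E,10Z)-5,10-bis(TBS-oxy)-3,7,7-trimethyldodeca-2,8,10-trien-1-ol | C/C=C(O[Si](C)(C)C(C)(C)C)/C=C/C(C)(C)C[C@@H](O[Si](C)(C)C(C)(C)C)C/C(C)=C/CO | intermediate
13 | (2E,5S,8E,10Z)-5,10-bis(TBS-oxy)-3,7,7-trimethyldodeca-2,8,10-trienal | C/C=C(O[Si](C)(C)C(C)(C)C)/C=C/C(C)(C)C[C@@H](O[Si](C)(C)C(C)(C)C)C/C(C)=C/C=O | intermediate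
14 | 2β,7-bis(TBS-oxy)-12,13,14,15,16-pentanorlabd-6-en-11-al, trans-fused (5β-H, 8α-CH3, 9α-CHO, 10α-CH3) (not isolated) | O=C[C@@H]1[C@H](C)C(O[Si](C)(C)C(C)(C)C)=C[C@@H]2C(C)(C)C[C@@H](O[Si](C)(C)C(C)(C)C)C[C@@]12C | intermediate
15 | 2β-(TBS-oxy)-7-oxo-12,13,14,15,16-pentanorlabdan-11-al, trans-fused (5β-H, 8α-CH3, 9α-CHO, 10α-CH3) | O=C[C@@H]1[C@H](C)C(=O)C[C@@H]2C(C)(C)C[C@@H](O[Si](C)(C)C(C)(C)C)C[C@@]12C | intermediate
16 | 2β-(TBS-oxy)-13,14,15,16-tetranorlabd-11-en-7-one (5β-H, 8β-CH3, 9β-H, 10α-CH3) | C=C[C@@H]1[C@@H](C)C(=O)C[C@@H]2C(C)(C)C[C@@H](O[Si](C)(C)C(C)(C)C)C[C@@]12C | intermediate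
17 | 2β-(TBS-oxy)-13,14,15,16-tetranorlabd-11-en-7β-ol (axial OH, 8β-CH3) | C=C[C@@H]1[C@@H](C)[C@@H](O)C[C@@H]2C(C)(C)C[C@@H](O[Si](C)(C)C(C)(C)C)C[C@@]12C | intermediate
18 | 2β-(TBS-oxy)-13,14,15,16-tetranorlabda-7,11-diene | C=C[C@@H]1C(C)=CC[C@@H]2C(C)(C)C[C@@H](O[Si](C)(C)C(C)(C)C)C[C@@]12C | intermediate
19 | 2β-(TBS-oxy)-12-(4,4,5,5-tetramethyl-1,3,2-dioxaborolan-2-yl)-13,14,15,16-tetranorlabd-7-ene | CC1(C)OB(CC[C@@H]2C(C)=CC[C@@H]3C(C)(C)C[C@@H](O[Si](C)(C)C(C)(C)C)C[C@@]23C)OC1(C)C | intermediate
20 | (R)-but-3-en-2-ol | C=C[C@@H](C)O | starting material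
21 | (R)-but-3-en-2-yl N,N-diisopropylcarbamate | C=C[C@@H](C)OC(=O)N(C(C)C)C(C)C | intermediate
22 | α-lithiated carbamate, Li in place of the carbinol H of 21 with retention (not isolated) | C=C[C@@]([Li])(C)OC(=O)N(C(C)C)C(C)C | intermediate
23 | lithium boronate complex of 22 with 19, C13–B bond formed with retention (not isolated) | C=C[C@@](C)(OC(=O)N(C(C)C)C(C)C)[B-]1(CC[C@@H]2C(C)=CC[C@@H]3C(C)(C)C[C@@H](O[Si](C)(C)C(C)(C)C)C[C@@]23C)OC(C)(C)C(C)(C)O1.[Li+] | intermediate
24 | tertiary allylic pinacol boronic ester at C13: 2β-(TBS-oxy)-13-(pinacolboryl)labda-7,14-diene (not isolated) | C=C[C@@](C)(B1OC(C)(C)C(C)(C)O1)CC[C@@H]2C(C)=CC[C@@H]3C(C)(C)C[C@@H](O[Si](C)(C)C(C)(C)C)C[C@@]23C | intermediate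
25 | (13S)-2β-(TBS-oxy)labda-7,14-dien-13-ol | C=C[C@@](C)(O)CC[C@@H]1C(C)=CC[C@@H]2C(C)(C)C[C@@H](O[Si](C)(C)C(C)(C)C)C[C@@]12C | intermediate
26 | (13S)-labda-7,14-diene-2β,13-diol (5β-H, 9β-H, 10α-CH3) | C=C[C@@](C)(O)CC[C@@H]1C(C)=CC[C@@H]2C(C)(C)C[C@@H](O)C[C@@]12C | intermediate
27 | 3-methylbut-2-enoic acid (senecioic acid) | CC(C)=CC(=O)O | starting material
28 | (13S)-2β-(3-methylbut-2-enoyloxy)labda-7,14-dien-13-ol (5β-H, 9β-H, 10α-CH3), CNP0252389.1 | C=C[C@@](C)(O)CC[C@@H]1C(C)=CC[C@@H]2C(C)(C)C[C@@H](OC(=O)C=C(C)C)C[C@@]12C | target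

Total step count: 17. Longest linear sequence: 16 steps (steps 1–13 and 15–17, from (R)-epichlorohydrin).

**Steps most likely to fail**

Step 9. The Lewis acid may strip the silyl dienol ether (protodesilylation or ionic Mukaiyama-type oligomerisation) or erode the endo and facial control. The fallback moves the cycloaddition to the ester oxidation level and runs it without any Lewis acid. It sets out from 11: heating (toluene, 180 °C, sealed tube, BHT) should give the ester cycloadduct F1, from which the endo isomer is separated. LiAlH4 (Et2O, 0 °C) reduces it to the primary alcohol F2, and Dess–Martin periodinane with NaHCO3 gives aldehyde 14. Treatment with 1 M HCl in THF then rejoins the route at 15.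

Step 15. Borylation may occur at the γ-terminus of the lithiated allyl carbamate, or the 1,2-metallate shift may fail or leak stereochemistry. The fallback sets C13 by Sharpless asymmetric epoxidation instead and sets out from 18. Hydroboration with 9-BBN (THF) gives the B-alkyl-9-BBN borane F3, which is coupled in situ with (Z)-3-iodobut-2-en-1-ol (PdCl2(dppf), AsPh3, Cs2CO3, DMF/H2O; B-alkyl Suzuki–Miyaura coupling) to the (Z)-allylic alcohol F4. Sharpless epoxidation with D-(−)-diethyl tartrate (Ti(Oi-Pr)4, t-BuOOH, 4 Å sieves, CH2Cl2, −20 °C) should give the epoxy alcohol F5 with the required C13 configuration. I2, PPh3 and imidazole convert it into the epoxy iodide F6, and zinc dust in refluxing ethanol opens this reductively to the tertiary vinyl carbinol, rejoining the route at 25.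

Step 12. Elimination may run toward C6 and give the C6=C7 isomer. The fallback makes the alkene by reductive removal of an enol triflate and sets out from 16. Under equilibrating conditions (Tf2O, 2,6-di-tert-butyl-4-methylpyridine, CH2Cl2) the ketone should give the more substituted enol triflate F7. Reduction with Pd(OAc)2, PPh3, Bu3N and HCO2H (DMF, 60 °C) rejoins the route at 18.

Further compounds
F1 | step 9 | methyl 2β,7-bis(TBS-oxy)-12,13,14,15,16-pentanorlabd-6-en-11-oate (5β-H, 8α-CH3, 9α-CO2Me, 10α-CH3) | COC(=O)[C@@H]1[C@H](C)C(O[Si](C)(C)C(C)(C)C)=C[C@@H]2C(C)(C)C[C@@H](O[Si](C)(C)C(C)(C)C)C[C@@]12C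
F2 | step 9 | 2β,7-bis(TBS-oxy)-12,13,14,15,16-pentanorlabd-6-en-11-ol | OC[C@@H]1[C@H](C)C(O[Si](C)(C)C(C)(C)C)=C[C@@H]2C(C)(C)C[C@@H](O[Si](C)(C)C(C)(C)C)C[C@@]12C
F3 | step 15 | B-alkyl-9-borabicyclo[3.3.1]nonane from 18, boron on C12 | B1(CC[C@@H]2C(C)=CC[C@@H]3C(C)(C)C[C@@H](O[Si](C)(C)C(C)(C)C)C[C@@]23C)C2CCCC1CCC2
F4 | step 15 | (13Z)-2β-(TBS-oxy)labda-7,13-dien-15-ol | OC/C=C(C)\CC[C@@H]1C(C)=CC[C@@H]2C(C)(C)C[C@@H](O[Si](C)(C)C(C)(C)C)C[C@@]12C
F5 | step 15 | 13,14-epoxy-2β-(TBS-oxy)labd-7-en-15-ol (cis-epoxide, C13 as in the target) | OC[C@H]1O[C@@]1(C)CC[C@@H]2C(C)=CC[C@@H]3C(C)(C)C[C@@H](O[Si](C)(C)C(C)(C)C)C[C@@]23C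
F6 | step 15 | 13,14-epoxy-15-iodo-2β-(TBS-oxy)labd-7-ene | IC[C@H]1O[C@@]1(C)CC[C@@H]2C(C)=CC[C@@H]3C(C)(C)C[C@@H](O[Si](C)(C)C(C)(C)C)C[C@@]23C
F7 | step 12 | 2β-(TBS-oxy)-13,14,15,16-tetranorlabda-7,11-dien-7-yl trifluoromethanesulfonate | C=C[C@@H]1C(C)=C(OS(=O)(=O)C(F)(F)F)C[C@@H]2C(C)(C)C[C@@H](O[Si](C)(C)C(C)(C)C)C[C@@]12C
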